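The carbocycle (C4a, C5, C6, C7, C8, C8a; chromanone numbering) is cut at C4a–C8a and C6–C7. This exploits the position of the quaternary C8 between C7 and C8a, both at the carbonyl oxidation level: the ring is a 2,2-dialkylmalonyl unit joined to the CH3–CO–CH2 unit (C4a, C5, C6) of a methyl ketone. In one operation an enantiopure malonyl chloride methyl ester acylates the kinetic enolate of an enantiopure methyl ketone, and the diketone dianion closes the ring by Dieckmann condensation. The ketone carries the future carboxyl group as a tert-butyl ester, so no late oxidation is needed. The cis-dimethylpyranone ring is added afterwards by C4a acylation and Mitsunobu closure.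

Key step: step 13

Assumption: the alkaloid-derived catalysts named in steps 6 and 9 are taken, by analogy with simpler α-alkyl malonates and 3-alkylglutaric anhydrides, to give the configurations drawn; if a test run shows the opposite sense, the pseudo-enantiomeric catalyst is used and nothing else changes.

Fragment A (steps 1–8): the quaternary malonyl chloride

Step 1
Reactants: 1 (1R,5R)-(+)-verbenone
Product: 2 (1R,3S)-3-acetyl-2,2-dimethylcyclobutane-1-carboxylic acid (cis-pinononic acid)
Conditions: RuCl3 (cat.), NaIO4, EtOAc/MeCN/H2O, rt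
Reagents that add atoms: sodium periodate, [Na+].[O-][I](=O)(=O)=O; water, O
Why: Oxidative cleavage of the enone C=C by RuO4 made in the flask turns C4 into the acetyl group and, after loss of C3 as CO2, C2 into the carboxyl group, so both bridgehead stereocentres of verbenone survive as the cis-1,3-disubstituted cyclobutane.

Step 2
Reactants: 2 cis-pinononic acid
Product: 3 (1R,3R)-2,2-dimethyl-3-(prop-1-en-2-yl)cyclobutane-1-carboxylic acid
Conditions: Ph3PCH3Br, KOtBu (2.5 equiv.), THF, 0 °C to rt; aq. HCl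
Reagents that add atoms: methyltriphenylphosphonium bromide, C[P+](c1ccccc1)(c1ccccc1)c1ccccc1.[Br-]
Why: Wittig methylenation of the methyl ketone, in which the carboxylate is an inert spectator that also protects the C1–H from the base, and the cis-1,3 arrangement, the favoured one for this ring, should be kept.

Step 3
Reactants: 3 isopropenyl acid
Product: 4 [(1R,3R)-2,2-dimethyl-3-(prop-1-en-2-yl)cyclobutyl]methanol
Conditions: LiAlH4, THF, 0 °C to rt
Reagents that add atoms: none
Why: Hydride reduction of the carboxylic acid to the primary alcohol, which leaves the 1,1-disubstituted alkene and both stereocentres untouched.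

Step 4
Reactants: 4 cyclobutylmethanol
Product: 5 (1R,3R)-1-(iodomethyl)-2,2-dimethyl-3-(prop-1-en-2-yl)cyclobutane
Conditions: I2, PPh3, imidazole, CH2Cl2, 0 °C to rt
Reagents that add atoms: iodine, II
Why: Appel-type iodination converts the primary alcohol into the iodide by SN2 displacement at the CH2 group, away from both stereocentres.

Step 5
Reactants: 5 cyclobutylmethyl iodide; 6 tert-butyl methyl malonate
Product: 7 1-tert-butyl 3-methyl 2-{[(1S,3R)-2,2-dimethyl-3-(prop-1-en-2-yl)cyclobutyl]methyl}propanedioate (both C2 epimers)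
Conditions: NaH, 6 (2 equiv.), DMF, 0 to 60 °C
Reagents that add atoms: none
Why: SN2 alkylation of the sodium malonate by the primary iodide in a dipolar aprotic solvent, with excess malonate to suppress dialkylation; the new malonate centre forms unselectively, which is of no consequence because it is planarised in the next step.

Step 6
Reactants: 7 monoalkylated mixed malonate; 8 prenyl bromide
Product: 9 1-tert-butyl 3-methyl (2S)-2-{[(1S,3R)-2,2-dimethyl-3-(prop-1-en-2-yl)cyclobutyl]methyl}-2-(3-methylbut-2-en-1-yl)propanedioate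
Conditions: N-(9-anthracenylmethyl)cinchonidinium chloride (10 mol%), 50% aq. KOH, toluene, −20 °C
Reagents that add atoms: none
Why: Asymmetric phase-transfer alkylation of an α-monosubstituted tert-butyl methyl malonate, in which the chiral ammonium cation covers one face of the enolate so that prenyl bromide enters from the other and the two different ester groups define the future C8; a minor C8 epimer would be a diastereomer and removable.

Step 7
Reactants: 9 quaternary mixed malonate
Product: 11 (2R)-2-{[(1S,3R)-2,2-dimethyl-3-(prop-1-en-2-yl)cyclobutyl]methyl}-2-(methoxycarbonyl)-5-methylhex-4-enoic acid, via trimethylsilyl ester 10 (not isolated)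
Conditions: TMSOTf, 2,6-lutidine, CH2Cl2, 0 °C; pH 4 buffer
Reagents that add atoms: none
Why: Silyl triflate-mediated cleavage of the tert-butyl ester (loss of 2-methylpropene from the O-silylated ester) under buffered, non-protic conditions that spare the methyl ester and the prenyl and isopropenyl groups, which a protic acid would lactonise or rearrange; work-up hydrolyses the silyl ester.

Step 8
Reactants: 11 malonic half-ester acid
Product: 12 methyl (2S)-2-(chlorocarbonyl)-2-{[(1S,3R)-2,2-dimethyl-3-(prop-1-en-2-yl)cyclobutyl]methyl}-5-methylhex-4-enoate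
Conditions: 1-chloro-N,N,2-trimethylprop-1-en-1-amine, CH2Cl2, 0 °C to rt
Reagents that add atoms: 1-chloro-N,N,2-trimethylprop-1-en-1-amine, CC(C)=C(Cl)N(C)C
Why: Neutral conversion of the acid into the acyl chloride with an α-chloroenamine, which releases no HCl onto the alkenes and cannot disturb the quaternary centre, since it bears no hydrogen and cannot form a ketene.

Fragment B (steps 9–12): the methyl ketone

Step 9
Reactants: 13 3-propylglutaric anhydride
Product: 14 (3S)-5-methoxy-5-oxo-3-propylpentanoic acid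
Conditions: MeOH, hydroquinidine anthraquinone-1,4-diyl diether (10 mol%), Et2O, −40 °C
Reagents that add atoms: methanol, CO
Why: Alkaloid-catalysed desymmetrising methanolysis of the prochiral anhydride, in which the chiral tertiary amine acts as general base and directs methanol to one of the two enantiotopic carbonyl groups, which sets the side-chain stereocentre.

Step 10
Reactants: 14 hemiester
Product: 15 1-tert-butyl 5-methyl (3R)-3-propylpentanedioate
Conditions: tert-butyl 2,2,2-trichloroacetimidate, BF3·OEt2 (cat.), CH2Cl2/cyclohexane, rt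
Reagents that add atoms: tert-butyl 2,2,2-trichloroacetimidate, CC(C)(C)OC(=N)C(Cl)(Cl)Cl
Why: Acid-catalysed tert-butylation of the free carboxylic acid by the trichloroacetimidate, which leaves the methyl ester and the stereocentre unchanged.

Step 11
Reactants: 15 mixed diester
Product: 16 (3R)-5-tert-butoxy-5-oxo-3-propylpentanoic acid
Conditions: LiOH (1.2 equiv.), THF/H2O, 0 °C; 1 M HCl
Reagents that add atoms: lithium hydroxide, [Li+].[OH-]
Why: Saponification that tells the two esters apart by steric hindrance, because hydroxide attacks the methyl ester while the tert-butyl ester is inert under these conditions.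

Step 12
Reactants: 16 tert-butyl half-ester acid
Product: 18 tert-butyl (3R)-5-oxo-3-propylhexanoate, via acyl chloride 17 (not isolated)
Conditions: 1-chloro-N,N,2-trimethylprop-1-en-1-amine, CH2Cl2, rt; then MeMgBr, Fe(acac)3 (3 mol%), THF, −78 °C
Reagents that add atoms: methylmagnesium bromide, C[Mg]Br
Why: The acid is activated as its chloride under neutral conditions and then undergoes iron-catalysed acylation of the Grignard reagent, which at −78 °C is faster than addition to the new ketone or to the tert-butyl ester.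

Key step

Step 13
Reactants: 12 malonyl chloride methyl ester; 18 tert-butyl (3R)-5-oxo-3-propylhexanoate
Product: 20 tert-butyl (3S)-3-[(5R)-2,4-dihydroxy-5-{[(1S,3R)-2,2-dimethyl-3-(prop-1-en-2-yl)cyclobutyl]methyl}-5-(3-methylbut-2-en-1-yl)-6-oxocyclohexa-1,3-dien-1-yl]hexanoate (trione in its dienol form), via open-chain 1,3-diketone 19 (not isolated)
Conditions: 18 (2.1 equiv.), LiN(i-Pr)2 (2.2 equiv.), THF, −78 °C; 12 (1 equiv.), −78 °C; then LiN(i-Pr)2 (2.5 equiv.), −78 to 0 °C; aq. NH4Cl
Reagents that add atoms: none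
Why: LiN(i-Pr)2 removes a CH3 proton of 18 under kinetic control and the lithium enolate attacks the acyl chloride of 12 by addition–elimination, which forms C4a–C8a and gives diketone 19, deprotonated at once by the second equivalent of enolate. More base turns the diketonate into the 1,3-dianion, whose terminal carbon C6 attacks the methyl ester and expels methoxide to form C6–C7, and the acidic trione is deprotonated as it forms, which drives the sequence. The closest known reaction type is Claisen acylation of a ketone enolate followed by Dieckmann cyclisation of a diketone dianion, as used for 2,2-dialkylcyclohexane-1,3,5-triones. The ring closes in a 6-(enolendo)-exo-trig mode, because both enolate carbons (C5 and C6) lie inside the new ring. No stereocentre is created: C8 stays tetrahedral throughout and the side-chain centre is not at a reacting carbon, so both are carried through unchanged. The step needs only chemoselective pairing, which is secured by the reactivity order acyl chloride > methyl ester > tert-butyl ester and by the order of deprotonation (CH3 first, CH2 only in the dianion).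

Fragment C (steps 14–16): the chiral acyl unit

Step 14
Reactants: 21 ethyl (3S)-3-hydroxybutanoate
Product: 22 ethyl (2S,3S)-3-hydroxy-2-methylbutanoate
Conditions: LiN(i-Pr)2 (2.2 equiv.), THF, −50 to −20 °C; MeI, DMPU, −78 to 0 °C
Reagents that add atoms: iodomethane, CI
Why: Fráter–Seebach alkylation, in which the chelated lithium alkoxide–enolate is methylated on the face away from the C3 methyl group and gives the anti (2S,3S) isomer.

Step 15
Reactants: 22 anti hydroxy ester
Product: 23 ethyl (2S,3S)-3-[(tert-butyldimethylsilyl)oxy]-2-methylbutanoate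
Conditions: TBSCl, imidazole, DMF, rt
Reagents that add atoms: tert-butyldimethylsilyl chloride, C[Si](C)(Cl)C(C)(C)C
Why: Imidazole-promoted silylation of the secondary alcohol, which does not touch either stereocentre.

Step 16
Reactants: 23 silyloxy ester
Product: 24 (2S,3S)-3-[(tert-butyldimethylsilyl)oxy]-2-methylbutanoic acid
Conditions: LiOH, THF/MeOH/H2O, rt; 1 M HCl, 0 °C
Reagents that add atoms: lithium hydroxide, [Li+].[OH-]
Why: Mild saponification of the ethyl ester at room temperature, conditions under which the α-centre of a β-silyloxy ester is normally retained and the silyl ether survives.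

Endgame (steps 17–20)

Step 17
Reactants: 20 trione; 24 silyloxy acid
Product: 26 tert-butyl (3S)-3-[(5R)-3-[(2S,3S)-3-{[tert-butyl(dimethyl)silyl]oxy}-2-methylbutanoyl]-2,4-dihydroxy-5-{[(1S,3R)-2,2-dimethyl-3-(prop-1-en-2-yl)cyclobutyl]methyl}-5-(3-methylbut-2-en-1-yl)-6-oxocyclohexa-1,3-dien-1-yl]hexanoate, via enol ester 25 (not isolated)
Conditions: DCC, DMAP (1.2 equiv.), CH2Cl2, 0 °C to rt
Reagents that add atoms: none
Why: Carbodiimide/DMAP C-acylation of a cyclic β-dicarbonyl compound, in which a first-formed enol ester undergoes a DMAP-mediated Fries-type O-to-C shift to C4a, the only unsubstituted carbon between two carbonyl groups, where the product is held as the hydrogen-bonded β-triketone.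

Step 18
Reactants: 26 silyl-protected acyl trione
Product: 27 tert-butyl (3S)-3-[(5R)-2,4-dihydroxy-3-[(2S,3S)-3-hydroxy-2-methylbutanoyl]-5-{[(1S,3R)-2,2-dimethyl-3-(prop-1-en-2-yl)cyclobutyl]methyl}-5-(3-methylbut-2-en-1-yl)-6-oxocyclohexa-1,3-dien-1-yl]hexanoate
Conditions: HF·pyridine, pyridine, THF, 0 °C to rt
Reagents that add atoms: none
Why: Fluoride cleavage of the silyl ether under pyridine buffering, mild enough to keep the tert-butyl ester and to avoid acid-catalysed dehydrative ring closure, which would retain the configuration at C2.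

Step 19
Reactants: 27 β-hydroxy acyl trione
Product: 28 tert-butyl (3S)-3-[(2R,3S,8R)-8-{[(1S,3R)-2,2-dimethyl-3-(prop-1-en-2-yl)cyclobutyl]methyl}-5-hydroxy-2,3-dimethyl-8-(3-methylbut-2-en-1-yl)-4,7-dioxo-3,4,7,8-tetrahydro-2H-chromen-6-yl]hexanoate
Conditions: PPh3, DIAD, toluene, 0 °C to rt
Reagents that add atoms: none
Why: Intramolecular Mitsunobu etherification (6-exo-tet), in which the acidic β-triketone displaces the activated secondary hydroxyl with inversion at C2 while C3 is untouched, so the anti hydroxy ketone gives the cis pyranone (C2 R, C3 S); closure through O8a is expected because O5 stays in the hydrogen bond to the C4 carbonyl group, which holds the side chain over O8a.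

Step 20
Reactants: 28 chromenedione tert-butyl ester
Product: 30 (3S)-3-[(2R,3S,8R)-8-{[(1S,3R)-2,2-dimethyl-3-(prop-1-en-2-yl)cyclobutyl]methyl}-5-hydroxy-2,3-dimethyl-8-(3-methylbut-2-en-1-yl)-4,7-dioxo-3,4,7,8-tetrahydro-2H-chromen-6-yl]hexanoic acid (CNP0364345.1), via bis(trimethylsilyl) derivative 29 (not isolated)
Conditions: TMSOTf, 2,6-lutidine, CH2Cl2, 0 °C; pH 4 buffer
Reagents that add atoms: none
Why: Silyl triflate-mediated tert-butyl ester cleavage under lutidine buffering, chosen because it uses neither protic acid (prenyl group, isopropenylcyclobutane) nor a base strong enough to enolise C3, and the silyl ester and silyl enol ether are hydrolysed on work-up.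

Compound list

1 | (1R,5R)-(+)-verbenone, (1R,5R)-4,6,6-trimethylbicyclo[3.1.1]hept-3-en-2-one | O=C1C=C(C)[C@H]2C[C@@H]1C2(C)C | starting material
2 | (1R,3S)-3-acetyl-2,2-dimethylcyclobutane-1-carboxylic acid (cis) | CC(=O)[C@H]1C[C@@H](C(=O)O)C1(C)C | intermediate
3 | (1R,3R)-2,2-dimethyl-3-(prop-1-en-2-yl)cyclobutane-1-carboxylic acid (cis) | C=C(C)[C@H]1C[C@@H](C(=O)O)C1(C)C | intermediate
4 | [(1R,3R)-2,2-dimethyl-3-(prop-1-en-2-yl)cyclobutyl]methanol | C=C(C)[C@H]1C[C@@H](CO)C1(C)C | intermediate
5 | (1R,3R)-1-(iodomethyl)-2,2-dimethyl-3-(prop-1-en-2-yl)cyclobutane | C=C(C)[C@H]1C[C@@H](CI)C1(C)C | intermediate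
6 | tert-butyl methyl malonate | COC(=O)CC(=O)OC(C)(C)C | starting material
7 | 1-tert-butyl 3-methyl 2-{[(1S,3R)-2,2-dimethyl-3-(prop-1-en-2-yl)cyclobutyl]methyl}propanedioate (both C2 epimers) | C=C(C)[C@H]1C[C@@H](CC(C(=O)OC)C(=O)OC(C)(C)C)C1(C)C | intermediate
8 | prenyl bromide, 1-bromo-3-methylbut-2-ene | CC(C)=CCBr | starting material
9 | 1-tert-butyl 3-methyl (2S)-2-{[(1S,3R)-2,2-dimethyl-3-(prop-1-en-2-yl)cyclobutyl]methyl}-2-(3-methylbut-2-en-1-yl)propanedioate | C=C(C)[C@H]1C[C@@H](C[C@@](C(=O)OC(C)(C)C)(CC=C(C)C)C(=O)OC)C1(C)C | intermediate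
10 | methyl trimethylsilyl (2S)-2-{[(1S,3R)-2,2-dimethyl-3-(prop-1-en-2-yl)cyclobutyl]methyl}-2-(3-methylbut-2-en-1-yl)propanedioate | C=C(C)[C@H]1C[C@@H](C[C@@](C(=O)O[Si](C)(C)C)(CC=C(C)C)C(=O)OC)C1(C)C | intermediate (not isolated)
11 | (2R)-2-{[(1S,3R)-2,2-dimethyl-3-(prop-1-en-2-yl)cyclobutyl]methyl}-2-(methoxycarbonyl)-5-methylhex-4-enoic acid | C=C(C)[C@H]1C[C@@H](C[C@@](C(=O)O)(CC=C(C)C)C(=O)OC)C1(C)C | intermediate
12 | methyl (2S)-2-(chlorocarbonyl)-2-{[(1S,3R)-2,2-dimethyl-3-(prop-1-en-2-yl)cyclobutyl]methyl}-5-methylhex-4-enoate | C=C(C)[C@H]1C[C@@H](C[C@@](C(=O)Cl)(CC=C(C)C)C(=O)OC)C1(C)C | intermediate (key-step precursor)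
13 | 3-propylglutaric anhydride, 4-propyloxane-2,6-dione | CCCC1CC(=O)OC(=O)C1 | starting material
14 | (3S)-5-methoxy-5-oxo-3-propylpentanoic acid | COC(=O)C[C@@H](CCC)CC(=O)O | intermediate
15 | 1-tert-butyl 5-methyl (3R)-3-propylpentanedioate | COC(=O)C[C@@H](CCC)CC(=O)OC(C)(C)C | intermediate
16 | (3R)-5-tert-butoxy-5-oxo-3-propylpentanoic acid | OC(=O)C[C@@H](CCC)CC(=O)OC(C)(C)C | intermediate
17 | tert-butyl (3S)-5-chloro-5-oxo-3-propylpentanoate | ClC(=O)C[C@@H](CCC)CC(=O)OC(C)(C)C | intermediate (not isolated)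
18 | tert-butyl (3R)-5-oxo-3-propylhexanoate | CC(=O)C[C@@H](CCC)CC(=O)OC(C)(C)C | intermediate (key-step precursor)
19 | 9-tert-butyl 1-methyl (2R,7R)-2-{[(1S,3R)-2,2-dimethyl-3-(prop-1-en-2-yl)cyclobutyl]methyl}-2-(3-methylbut-2-en-1-yl)-3,5-dioxo-7-propylnonanedioate | C=C(C)[C@H]1C[C@@H](C[C@@](CC=C(C)C)(C(=O)OC)C(=O)CC(=O)C[C@@H](CCC)CC(=O)OC(C)(C)C)C1(C)C | intermediate (not isolated)
20 | tert-butyl (3S)-3-[(5R)-2,4-dihydroxy-5-{[(1S,3R)-2,2-dimethyl-3-(prop-1-en-2-yl)cyclobutyl]methyl}-5-(3-methylbut-2-en-1-yl)-6-oxocyclohexa-1,3-dien-1-yl]hexanoate (trione, dienol form) | C=C(C)[C@H]1C[C@@H](C[C@@]2(CC=C(C)C)C(=O)C([C@@H](CCC)CC(=O)OC(C)(C)C)=C(O)C=C2O)C1(C)C | intermediate (key-step product)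
21 | ethyl (3S)-3-hydroxybutanoate | CCOC(=O)C[C@H](C)O | starting material
22 | ethyl (2S,3S)-3-hydroxy-2-methylbutanoate | CCOC(=O)[C@@H](C)[C@H](C)O | intermediate
23 | ethyl (2S,3S)-3-[(tert-butyldimethylsilyl)oxy]-2-methylbutanoate | CCOC(=O)[C@@H](C)[C@H](C)O[Si](C)(C)C(C)(C)C | intermediate
24 | (2S,3S)-3-[(tert-butyldimethylsilyl)oxy]-2-methylbutanoic acid | OC(=O)[C@@H](C)[C@H](C)O[Si](C)(C)C(C)(C)C | intermediate
25 | enol ester of 20 with 24 (drawn as the O5 ester; the site of O-acylation is immaterial) | C=C(C)[C@H]1C[C@@H](C[C@@]2(CC=C(C)C)C(=O)C([C@@H](CCC)CC(=O)OC(C)(C)C)=C(OC(=O)[C@@H](C)[C@H](C)O[Si](C)(C)C(C)(C)C)C=C2O)C1(C)C | intermediate (not isolated)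
26 | tert-butyl (3S)-3-[(5R)-3-[(2S,3S)-3-{[tert-butyl(dimethyl)silyl]oxy}-2-methylbutanoyl]-2,4-dihydroxy-5-{[(1S,3R)-2,2-dimethyl-3-(prop-1-en-2-yl)cyclobutyl]methyl}-5-(3-methylbut-2-en-1-yl)-6-oxocyclohexa-1,3-dien-1-yl]hexanoate | C=C(C)[C@H]1C[C@@H](C[C@@]2(CC=C(C)C)C(=O)C([C@@H](CCC)CC(=O)OC(C)(C)C)=C(O)C(C(=O)[C@@H](C)[C@H](C)O[Si](C)(C)C(C)(C)C)=C2O)C1(C)C | intermediate
27 | tert-butyl (3S)-3-[(5R)-2,4-dihydroxy-3-[(2S,3S)-3-hydroxy-2-methylbutanoyl]-5-{[(1S,3R)-2,2-dimethyl-3-(prop-1-en-2-yl)cyclobutyl]methyl}-5-(3-methylbut-2-en-1-yl)-6-oxocyclohexa-1,3-dien-1-yl]hexanoate | C=C(C)[C@H]1C[C@@H](C[C@@]2(CC=C(C)C)C(=O)C([C@@H](CCC)CC(=O)OC(C)(C)C)=C(O)C(C(=O)[C@@H](C)[C@H](C)O)=C2O)C1(C)C | intermediate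
28 | tert-butyl (3S)-3-[(2R,3S,8R)-8-{[(1S,3R)-2,2-dimethyl-3-(prop-1-en-2-yl)cyclobutyl]methyl}-5-hydroxy-2,3-dimethyl-8-(3-methylbut-2-en-1-yl)-4,7-dioxo-3,4,7,8-tetrahydro-2H-chromen-6-yl]hexanoate | C=C(C)[C@H]1C[C@@H](C[C@@]2(CC=C(C)C)C(=O)C([C@@H](CCC)CC(=O)OC(C)(C)C)=C(O)C3=C2O[C@H](C)[C@H](C)C3=O)C1(C)C | intermediate
29 | trimethylsilyl ester and 5-O-trimethylsilyl enol ether of 30 | C=C(C)[C@H]1C[C@@H](C[C@@]2(CC=C(C)C)C(=O)C([C@@H](CCC)CC(=O)O[Si](C)(C)C)=C(O[Si](C)(C)C)C3=C2O[C@H](C)[C@H](C)C3=O)C1(C)C | intermediate (not isolated)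
30 | (3S)-3-[(2R,3S,8R)-8-{[(1S,3R)-2,2-dimethyl-3-(prop-1-en-2-yl)cyclobutyl]methyl}-5-hydroxy-2,3-dimethyl-8-(3-methylbut-2-en-1-yl)-4,7-dioxo-3,4,7,8-tetrahydro-2H-chromen-6-yl]hexanoic acid (CNP0364345.1) | C=C(C)[C@H]1C[C@@H](C[C@@]2(CC=C(C)C)C(=O)C([C@@H](CCC)CC(=O)O)=C(O)C3=C2O[C@H](C)[C@H](C)C3=O)C1(C)C | target

Total step count: 20 (fragment A 8, fragment B 4, key step 1, fragment C 3, endgame 4).
Longest linear sequence: 13 steps (steps 1–8, 13, 17–20).

Steps most likely to fail

Step 13 (key step). The hindered acyl chloride may acylate the enolate on oxygen, or only transfer a proton, and the dianion may close slowly onto an ester that sits on a quaternary carbon. The fallback sets out from 12 and 18 and forms the first bond by aldol addition, which has no O/C ambiguity. 12 is reduced with LiAlH(OtBu)3 (THF, −78 °C) to the non-enolisable formyl ester, methyl (2R)-2-{[(1S,3R)-2,2-dimethyl-3-(prop-1-en-2-yl)cyclobutyl]methyl}-2-formyl-5-methylhex-4-enoate F1. The lithium enolate of 18 (LiN(i-Pr)2, THF, −78 °C) adds to F1 to give the β-hydroxy ketone, 9-tert-butyl 1-methyl (2R,7R)-2-{[(1S,3R)-2,2-dimethyl-3-(prop-1-en-2-yl)cyclobutyl]methyl}-3-hydroxy-2-(3-methylbut-2-en-1-yl)-5-oxo-7-propylnonanedioate F2, as both carbinol epimers. Oxidation with the periodinane DMP (1,1,1-triacetoxy-1,1-dihydro-1,2-benziodoxol-3(1H)-one, CH2Cl2, rt) gives diketone 19, where the route is rejoined. 19 is then isolated and cyclised on its own with LiN(i-Pr)2 (3 equiv., THF, −78 to 0 °C) to 20.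

Step 19. The activated hydroxyl may be lost by elimination to the tigloyl ketone, which would erase C2 and C3, or the ring may close through O5 and not O8a. The fallback sets out from 20 and closes the ring by conjugate addition in place of substitution. 20 is C-acylated with tiglic acid (DCC, DMAP, CH2Cl2) to the tigloyl trione, tert-butyl (3S)-3-[(5R)-2,4-dihydroxy-5-{[(1S,3R)-2,2-dimethyl-3-(prop-1-en-2-yl)cyclobutyl]methyl}-3-[(2E)-2-methylbut-2-enoyl]-5-(3-methylbut-2-en-1-yl)-6-oxocyclohexa-1,3-dien-1-yl]hexanoate F3. Quinine in chlorobenzene at rt (quinidine if the sense is opposite) should then mediate the intramolecular oxa-Michael addition and protonate C3 under kinetic control to the cis isomer, which gives 28, where the route is rejoined. Because this closure is reversible until C3 is protonated, it also favours the O8a isomer, which keeps the hydrogen-bonded 5-OH/4-oxo pair.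

Step 6. Facial selectivity of the prenylation may be poor, because only the catalyst tells the two ester groups of the enolate apart. The fallback sets out from 5 and replaces asymmetric alkylation by enzymatic differentiation of two like esters. Dimethyl malonate is alkylated with 5 (NaH, DMF, 60 °C) to dimethyl 2-{[(1S,3R)-2,2-dimethyl-3-(prop-1-en-2-yl)cyclobutyl]methyl}propanedioate F4. Prenylation with 8 (NaH, THF) gives dimethyl 2-{[(1S,3R)-2,2-dimethyl-3-(prop-1-en-2-yl)cyclobutyl]methyl}-2-(3-methylbut-2-en-1-yl)propanedioate F5, in which the malonate carbon is not yet a stereocentre. Pig-liver esterase (phosphate buffer pH 7.5, DMSO co-solvent, rt) hydrolyses one of the two diastereotopic ester groups to 11, where the route is rejoined. The two possible half-esters are diastereomers, so the unwanted one can be removed by crystallisation of an amine salt.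

Further compounds
F1 | step 13 | methyl (2R)-2-{[(1S,3R)-2,2-dimethyl-3-(prop-1-en-2-yl)cyclobutyl]methyl}-2-formyl-5-methylhex-4-enoate | C=C(C)[C@H]1C[C@@H](C[C@@](C=O)(CC=C(C)C)C(=O)OC)C1(C)C
F2 | step 13 | 9-tert-butyl 1-methyl (2R,7R)-2-{[(1S,3R)-2,2-dimethyl-3-(prop-1-en-2-yl)cyclobutyl]methyl}-3-hydroxy-2-(3-methylbut-2-en-1-yl)-5-oxo-7-propylnonanedioate (both C3 epimers) | C=C(C)[C@H]1C[C@@H](C[C@@](CC=C(C)C)(C(=O)OC)C(O)CC(=O)C[C@@H](CCC)CC(=O)OC(C)(C)C)C1(C)C
F3 | step 19 | tert-butyl (3S)-3-[(5R)-2,4-dihydroxy-5-{[(1S,3R)-2,2-dimethyl-3-(prop-1-en-2-yl)cyclobutyl]methyl}-3-[(2E)-2-methylbut-2-enoyl]-5-(3-methylbut-2-en-1-yl)-6-oxocyclohexa-1,3-dien-1-yl]hexanoate | C=C(C)[C@H]1C[C@@H](C[C@@]2(CC=C(C)C)C(=O)C([C@@H](CCC)CC(=O)OC(C)(C)C)=C(O)C(C(=O)/C(C)=C/C)=C2O)C1(C)C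
F4 | step 6 | dimethyl 2-{[(1S,3R)-2,2-dimethyl-3-(prop-1-en-2-yl)cyclobutyl]methyl}propanedioate | C=C(C)[C@H]1C[C@@H](CC(C(=O)OC)C(=O)OC)C1(C)C
F5 | step 6 | dimethyl 2-{[(1S,3R)-2,2-dimethyl-3-(prop-1-en-2-yl)cyclobutyl]methyl}-2-(3-methylbut-2-en-1-yl)propanedioate | C=C(C)[C@H]1C[C@@H](CC(CC=C(C)C)(C(=O)OC)C(=O)OC)C1(C)C
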